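The synthesis rests on disconnecting ring B at O1–C8a and, in the same operation, the C8–CH3 bond of ring A. Because O1 (on C8a) and the methyl group (on C8) sit on adjacent ring-A carbons, and C8a is flanked by C4a, which carries the C4–C3 tether to the carbinol carbon C2, a C8≡C8a aryne can be closed by the tethered tertiary alkoxide and the resulting C8 anion methylated in one flask. The precursor is an open-chain (R)-tertiary carbinol bearing a 2-fluoro-5-silyloxyphenyl group, assembled from farnesol-derived (R)-nerolidol and silylated 3-bromo-4-fluorophenol; the acid terminus is introduced afterwards by allylic oxidation.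

Key step: step 6

Remark: ring atoms carry chroman numbers (O1, C2, C3, C4, C4a, C5 to C8, C8a) and side-chain atoms primed numbers; the tertiary hydroxyl group of the nerolidol intermediate is assumed to tolerate 9-BBN unprotected, any O–B bond being hydrolysed in the aqueous coupling medium.

Step 1
Reactants: 1 3-bromo-4-fluorophenol
Product: 2 (3-bromo-4-fluorophenoxy)triisopropylsilane
Conditions: i-Pr3SiCl, imidazole, DMF, rt
Reagents that add atoms: chlorotriisopropylsilane, CC(C)[Si](Cl)(C(C)C)C(C)C
Why: Imidazole-promoted silylation of a phenol is routine, and the bulky triisopropylsilyl ether is chosen because it should survive organolithium, coupling and oxidation conditions and cannot direct metalation to its own ortho positions.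

Step 2
Reactants: 3 (2E,6E)-farnesol
Product: 4 (2R,3R)-2,3-epoxyfarnesol, [(2R,3R)-3-[(3E)-4,8-dimethylnona-3,7-dienyl]-3-methyloxiran-2-yl]methanol
Conditions: Ti(OiPr)4 (cat.), D-(−)-diethyl tartrate (cat.), t-BuOOH, 4 Å MS, CH2Cl2, −20 °C
Reagents that add atoms: tert-butyl hydroperoxide, CC(C)(C)OO
Why: In the Sharpless asymmetric epoxidation the titanium tartrate binds the allylic hydroxyl, so only the 2,3-alkene is epoxidized, and the D-(−)-tartrate ligand should deliver oxygen to the face that gives the (2R,3R) epoxide, which fixes the carbon that becomes C2 of the chroman.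

Step 3
Reactants: 4 (2R,3R)-2,3-epoxyfarnesol
Product: 5 (2S,3R)-3-[(3E)-4,8-dimethylnona-3,7-dienyl]-2-(iodomethyl)-3-methyloxirane
Conditions: I2, PPh3, imidazole, Et2O/MeCN, 0 °C
Reagents that add atoms: iodine, II
Why: Appel-type iodination replaces the primary hydroxyl by SN2 attack of iodide on the alkoxyphosphonium ion under buffered conditions that leave the epoxide intact (the C2 descriptor changes to S only because the CH2I group now outranks C3).

Step 4
Reactants: 5 (2S,3R)-3-[(3E)-4,8-dimethylnona-3,7-dienyl]-2-(iodomethyl)-3-methyloxirane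
Product: 6 (3R,6E)-nerolidol, (3R,6E)-3,7,11-trimethyldodeca-1,6,10-trien-3-ol
Conditions: Zn dust, EtOH, reflux
Reagents that add atoms: none
Why: Zinc inserts into the C–I bond and the organozinc undergoes reductive β-elimination with opening of the epoxide at the C2–O bond, so the C3–O bond is never broken and the tertiary vinyl carbinol should retain the configuration set in step 2.

Step 5
Reactants: 6 (3R,6E)-nerolidol; 2 (3-bromo-4-fluorophenoxy)triisopropylsilane
Product: 8 (3R,6E)-1-[2-fluoro-5-(triisopropylsilyloxy)phenyl]-3,7,11-trimethyldodeca-6,10-dien-3-ol, via B-alkyl-9-BBN adduct 7 (not isolated)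
Conditions: 9-BBN (2 equiv), THF, 0 °C to rt; then 2, Pd(dppf)Cl2 (5 mol%), aq. K3PO4, THF/DMF, 50 °C
Reagents that add atoms: none
Why: 9-BBN hydroborates the monosubstituted vinyl group far faster than the two trisubstituted alkenes and places boron on the terminal carbon, and the resulting B-alkyl borane should undergo Suzuki–Miyaura coupling at the C–Br bond while the C–F bond and the silyl ether stay intact.

Step 6
Reactants: 8 (3R,6E)-1-[2-fluoro-5-(triisopropylsilyloxy)phenyl]-3,7,11-trimethyldodeca-6,10-dien-3-ol; 9 iodomethane
Product: 14 (2R)-2-[(3E)-4,8-dimethylnona-3,7-dienyl]-2,8-dimethyl-6-(triisopropylsilyloxy)chroman, via lithium alkoxide 10 (not isolated), via C8-lithiated fluoroarene 11 (not isolated), via C8–C8a aryne 12 (not isolated), via 8-lithiochroman 13 (not isolated)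
Conditions: n-BuLi (1.05 equiv), THF (0.02 M), −78 °C; s-BuLi (1.1 equiv), −78 °C, 1 h; −78 to −20 °C; CH3I (3 equiv), −78 °C to rt
Reagents that add atoms: iodomethane, CI
Why: n-BuLi first converts the carbinol into lithium alkoxide 10 and s-BuLi then removes H8, the kinetically most acidic ring proton because it alone lies beside fluorine, to give 11; on warming, 11 loses LiF to form aryne 12, the tethered alkoxide adds to C8a, and the C8 carbanion of 13 is alkylated by CH3I in an SN2 reaction. The closest known reaction type is the base-induced aryne cyclization of halobenzenes that carry a tethered alkoxide or amide, followed by electrophilic capture of the new aryllithium, as used for chromans, dihydrobenzofurans and indolines. Ring B closes in a 6-exo-dig sense, O1 bonding to C8a, the only aryne carbon that the three-atom tether from C4a can reach without a meta bridge. No stereocenter is created, and C2 takes part in no bond change, so it should keep the R configuration installed in step 2. The step needs site-selective metalation, secured by the acidifying fluorine and by the bulky, non-coordinating OSi(iPr)3 group that screens H5 and H7, and regioselective aryne addition, secured by the tether, which also leaves the carbanion on C8 beside the unhindered C7–H where CH3I has free access. High dilution, only a slight excess of s-BuLi and slow warming are specified so that the intramolecular addition should outrun attack of any organolithium on the aryne.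

Step 7
Reactants: 14 (2R)-2-[(3E)-4,8-dimethylnona-3,7-dienyl]-2,8-dimethyl-6-(triisopropylsilyloxy)chroman
Product: 16 (2E,6E)-9-[(2R)-2,8-dimethyl-6-(triisopropylsilyloxy)chroman-2-yl]-2,6-dimethylnona-2,6-dienal, via allylic alcohol 15 (not isolated)
Conditions: SeO2 (0.3 equiv), t-BuOOH, salicylic acid (cat.), CH2Cl2, 0 °C to rt; then MnO2, CH2Cl2, rt
Reagents that add atoms: selenium dioxide, O=[Se]=O; tert-butyl hydroperoxide, CC(C)(C)OO
Why: Catalytic SeO2 with t-BuOOH performs the allylic oxidation (ene reaction followed by [2,3]-sigmatropic shift) preferentially at the (E)-methyl group of the terminal, least hindered trisubstituted alkene, and MnO2 then converges the unpurified mixture of allylic alcohol 15 and enal onto the (E)-enal without touching the silyl ether or the alkenes.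

Step 8
Reactants: 16 (2E,6E)-9-[(2R)-2,8-dimethyl-6-(triisopropylsilyloxy)chroman-2-yl]-2,6-dimethylnona-2,6-dienal
Product: 17 (2E,6E)-9-[(2R)-2,8-dimethyl-6-(triisopropylsilyloxy)chroman-2-yl]-2,6-dimethylnona-2,6-dienoic acid
Conditions: NaClO2, NaH2PO4, 2-methyl-2-butene, t-BuOH/THF/H2O, 0 °C to rt
Reagents that add atoms: sodium chlorite, [Na+].[O-]Cl=O
Why: The Pinnick oxidation converts the enal into the acid without isomerizing the conjugated (E)-alkene, the large excess of 2-methyl-2-butene intercepting hypochlorous acid before it can attack the alkenes or the electron-rich ring, whose phenol is still masked.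

Step 9
Reactants: 17 (2E,6E)-9-[(2R)-2,8-dimethyl-6-(triisopropylsilyloxy)chroman-2-yl]-2,6-dimethylnona-2,6-dienoic acid
Product: 18 (2E,6E)-9-[(2R)-6-hydroxy-2,8-dimethylchroman-2-yl]-2,6-dimethylnona-2,6-dienoic acid (target)
Conditions: Bu4NF (2.5 equiv), THF, 0 °C to rt, under argon; pH 4 buffer work-up
Reagents that add atoms: none
Why: Fluoride-mediated desilylation, driven by formation of the strong Si–F bond, should cleave the aryl silyl ether while leaving the acid, both alkenes and the C2 stereocenter untouched, and the mildly acidic work-up returns the free phenol and carboxylic acid.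

Compound list
1 | 3-bromo-4-fluorophenol | Oc1ccc(F)c(Br)c1 | starting material
2 | (3-bromo-4-fluorophenoxy)triisopropylsilane | CC(C)[Si](Oc1ccc(F)c(Br)c1)(C(C)C)C(C)C | intermediate
3 | (2E,6E)-farnesol | OC/C=C(\C)CC/C=C(\C)CCC=C(C)C | starting material
4 | (2R,3R)-2,3-epoxyfarnesol, [(2R,3R)-3-[(3E)-4,8-dimethylnona-3,7-dienyl]-3-methyloxiran-2-yl]methanol | OC[C@H]1O[C@]1(C)CC/C=C(\C)CCC=C(C)C | intermediate
5 | (2S,3R)-3-[(3E)-4,8-dimethylnona-3,7-dienyl]-2-(iodomethyl)-3-methyloxirane | IC[C@H]1O[C@]1(C)CC/C=C(\C)CCC=C(C)C | intermediate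
6 | (3R,6E)-nerolidol, (3R,6E)-3,7,11-trimethyldodeca-1,6,10-trien-3-ol | C/C(=C\CC[C@](O)(C)C=C)CCC=C(C)C | intermediate
7 | 9-[(3S,6E)-3-hydroxy-3,7,11-trimethyldodeca-6,10-dienyl]-9-borabicyclo[3.3.1]nonane (same spatial arrangement at the carbinol carbon as in 6; descriptor S because boron ranks below carbon) | C/C(=C\CC[C@](O)(C)CCB1C2CCCC1CCC2)CCC=C(C)C | intermediate
8 | (3R,6E)-1-[2-fluoro-5-(triisopropylsilyloxy)phenyl]-3,7,11-trimethyldodeca-6,10-dien-3-ol | C/C(=C\CC[C@](O)(C)CCc1cc(O[Si](C(C)C)(C(C)C)C(C)C)ccc1F)CCC=C(C)C | intermediate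
9 | iodomethane | CI | starting material
10 | lithium (3R,6E)-1-[2-fluoro-5-(triisopropylsilyloxy)phenyl]-3,7,11-trimethyldodeca-6,10-dien-3-olate | C/C(=C\CC[C@](O[Li])(C)CCc1cc(O[Si](C(C)C)(C(C)C)C(C)C)ccc1F)CCC=C(C)C | intermediate
11 | lithium alkoxide of 8 lithiated at the ring carbon beside fluorine (future C8) | C/C(=C\CC[C@](O[Li])(C)CCc1cc(O[Si](C(C)C)(C(C)C)C(C)C)cc([Li])c1F)CCC=C(C)C | intermediate
12 | lithium alkoxide of the aryne with the triple bond between future C8 and C8a | C/C(=C\CC[C@](O[Li])(C)CCC1=CC(O[Si](C(C)C)(C(C)C)C(C)C)=CC#C1)CCC=C(C)C | intermediate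
13 | (2R)-2-[(3E)-4,8-dimethylnona-3,7-dienyl]-8-lithio-2-methyl-6-(triisopropylsilyloxy)chroman | C/C(=C\CC[C@]1(C)CCc2cc(O[Si](C(C)C)(C(C)C)C(C)C)cc([Li])c2O1)CCC=C(C)C | intermediate
14 | (2R)-2-[(3E)-4,8-dimethylnona-3,7-dienyl]-2,8-dimethyl-6-(triisopropylsilyloxy)chroman | C/C(=C\CC[C@]1(C)CCc2cc(O[Si](C(C)C)(C(C)C)C(C)C)cc(C)c2O1)CCC=C(C)C | intermediate
15 | (2E,6E)-9-[(2R)-2,8-dimethyl-6-(triisopropylsilyloxy)chroman-2-yl]-2,6-dimethylnona-2,6-dien-1-ol | C/C(=C\CC[C@]1(C)CCc2cc(O[Si](C(C)C)(C(C)C)C(C)C)cc(C)c2O1)CC/C=C(\C)CO | intermediate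
16 | (2E,6E)-9-[(2R)-2,8-dimethyl-6-(triisopropylsilyloxy)chroman-2-yl]-2,6-dimethylnona-2,6-dienal | C/C(=C\CC[C@]1(C)CCc2cc(O[Si](C(C)C)(C(C)C)C(C)C)cc(C)c2O1)CC/C=C(\C)C=O | intermediate
17 | (2E,6E)-9-[(2R)-2,8-dimethyl-6-(triisopropylsilyloxy)chroman-2-yl]-2,6-dimethylnona-2,6-dienoic acid | C/C(=C\CC[C@]1(C)CCc2cc(O[Si](C(C)C)(C(C)C)C(C)C)cc(C)c2O1)CC/C=C(\C)C(=O)O | intermediate
18 | (2E,6E)-9-[(2R)-6-hydroxy-2,8-dimethylchroman-2-yl]-2,6-dimethylnona-2,6-dienoic acid | C/C(=C\CC[C@]1(C)CCc2cc(O)cc(C)c2O1)CC/C=C(\C)C(=O)O | target

Total step count: 9. Longest linear sequence: 8 steps (steps 2 to 9, from farnesol 3 to target 18); step 1 is a one-step side branch.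

Steps most likely to fail

Step 6. The aryne may be consumed by intermolecular attack of an organolithium before the tertiary alkoxide closes ring B, metalation may stray from H8, or the C8 carbanion may be protonated before it meets CH3I. The fallback closes ring B by palladium-catalysed intramolecular C–O coupling on an aryl bromide that already carries the C8 methyl group. It sets out from 6 and comes back at 14. Commercial 3-bromo-5-methylphenol (Cc1cc(O)cc(Br)c1) would be brominated para to the hydroxyl group (Bu4NBr3, CH2Cl2/MeOH) to give 3,4-dibromo-5-methylphenol F1, which would be silylated (i-Pr3SiCl, imidazole, DMF) to (3,4-dibromo-5-methylphenoxy)triisopropylsilane F2. Borane 7, made from 6 as in step 5, would be coupled with F2 under the Suzuki–Miyaura conditions of step 5; reaction is expected at the less hindered C3–Br, which is not para to the oxygen donor, giving (3R,6E)-1-[2-bromo-3-methyl-5-(triisopropylsilyloxy)phenyl]-3,7,11-trimethyldodeca-6,10-dien-3-ol F3. Intramolecular aryl etherification of the tertiary alcohol (Pd(OAc)2, 2-(di-tert-butylphosphino)-1,1'-binaphthyl, Cs2CO3, toluene, 80 °C) would then give 14 with C2 untouched.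

Step 7. Oxidation may be spread over the allylic positions of the internal C3'=C4' alkene as well as the terminal methyl group, conversion may stall, or over-oxidation may occur. The fallback replaces allylic oxidation by olefin cross-metathesis. It sets out from 14 and comes back at 16. Compound 14 would be treated with excess methacrolein (CC(=C)C=O) and the second-generation Hoveyda–Grubbs catalyst in CH2Cl2 at 40 °C. The terminal isopropylidene group, the least hindered trisubstituted alkene, should exchange its CMe2 end for the formyl-bearing carbon with loss of 2-methylpropene, giving the (E)-enal 16 directly; no new compound arises on the way (F0).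

Step 5. Transmetalation of the hydroxyl-bearing alkylborane may be slow, protodeboronation may compete, or the aryl silyl ether may be eroded in the aqueous base. The fallback forms the aryl–carbon bond by a Heck reaction and then saturates the new alkene selectively. It sets out from 6 and 2 and comes back at 8. Heck coupling (Pd(OAc)2, P(o-tol)3, Et3N, MeCN, 80 °C) should arylate the terminal vinyl carbon to give (1E,3R,6E)-1-[2-fluoro-5-(triisopropylsilyloxy)phenyl]-3,7,11-trimethyldodeca-1,6,10-trien-3-ol F4; the carbinol carbon has no hydrogen, so no carbonyl compound can form. Diimide generated from 2-nitrobenzenesulfonyl hydrazide and Et3N (CH2Cl2, rt) should then reduce only the disubstituted C1=C2 alkene, leaving the trisubstituted alkenes, and give 8.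

Further compounds
F1 | step 6 | 3,4-dibromo-5-methylphenol | Cc1cc(O)cc(Br)c1Br
F2 | step 6 | (3,4-dibromo-5-methylphenoxy)triisopropylsilane | Cc1cc(O[Si](C(C)C)(C(C)C)C(C)C)cc(Br)c1Br
F3 | step 6 | (3R,6E)-1-[2-bromo-3-methyl-5-(triisopropylsilyloxy)phenyl]-3,7,11-trimethyldodeca-6,10-dien-3-ol | C/C(=C\CC[C@](O)(C)CCc1cc(O[Si](C(C)C)(C(C)C)C(C)C)cc(C)c1Br)CCC=C(C)C
F0 | step 7 | none | none
F4 | step 5 | (1E,3R,6E)-1-[2-fluoro-5-(triisopropylsilyloxy)phenyl]-3,7,11-trimethyldodeca-1,6,10-trien-3-ol | C/C(=C\CC[C@](O)(C)/C=C/c1cc(O[Si](C(C)C)(C(C)C)C(C)C)ccc1F)CCC=C(C)C
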